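## Structural features

The target (32) is a monocyclic bisabolane-type sesquiterpenoid: a cyclohexanone ring C1–C6 in which every carbon is substituted, joined through C1 to an open chain C7–C11 whose C7 carries the exocyclic methylene C14, whose C8 carries an angelate and whose C10/C11 form a trisubstituted oxirane. Five ring stereocentres follow one another (C1, C2, C3, C4 and, across the C5 carbonyl, C6), while the chain centres C8 and C10 stand 1,3 to each other and C8 stands 1,3 to C1 through the sp2 carbon C7. On the ring, C7 on C1 and the tertiary hydroxyl on C4 occupy one face (the top face below) and the oxygens on C2, C3 and C6 the other, so that in the chair the C1, C2 and C6 substituents are equatorial and the C3 and C4 hydroxyls are trans-diaxial. Fragile are the three angelates (Z to E isomerisation, acyl migration, base), the tertiary α-ketol at C4/C5, the enolisable α-acyloxy centre C6, the allylic ester at C8 and the acid-labile oxirane, and in every precursor with a carbonyl at C7 both β-carbons (C2 and C6) bear leaving groups. The real difficulty is not the carbon skeleton but the oxygen atoms on the consecutive carbons C2 to C6 and on C8, which end in four different states (ester, free secondary alcohol, free tertiary alcohol, ketone) and must be told apart while the contiguous stereochemistry is built. The key step exploits the cis-1,4 relation of C7 and the C4 oxygen: joined as a lactone C7(=O)–O–C4 they turn ring and bridge into a 2-oxabicyclo[2.2.2]octane, which is the [4+2] adduct of a 2-pyranone, and the cis C2/C3 oxygens on the opposite face are then the mark of a cis-dioxygenated alkene that has added endo. A check of the descriptors shows that this endo adduct (7) carries exactly the C1–C4 configuration of 32; what the plan has to handle are three chemical traps (hydroboration gives the C5 alcohol and not the ketone, a cyclic carbonate does not survive carbon nucleophiles, an allylic oxidation at C8 would lose to the C10=C11 unit) and the source of absolute configuration, which is built into the diene as an enantiopure, oxidatively removable ether.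

## Logic of the disconnections

32 to 31: the two C–O bonds of the C10/C11 oxirane are cut last. The oxirane is the most acid-sensitive group and C10 is too remote for substrate control, so every acidic step is placed before it. The forward step must be a catalyst-controlled oxygen transfer that picks the electron-rich trisubstituted alkene over C7=C14 and the three enoate double bonds, at a pH the esters and the ketol tolerate.

31 to 30 and 24, then 30 to 29: the C2 ester C–O bond is cut, then the C2/C3 diol is returned to its acetonide. The diol is unveiled only when C5 is already a ketone, so the only acylable hydroxyls are the equatorial one on C2 and the axial, neopentyl one on C3. The forward step must be site-selective and must keep the Z geometry of the acyl group.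

29 to 28 to 27: the C5 carbonyl is traced back to the C5 alcohol and this to its silyl ether. A ketone at C5 cannot pass organometallic or hydride steps and must not exist next to a free C6 hydroxyl, so it is made after O6 is esterified and while O3 is still masked. This demands a desilylation without acyl shift from O6 to O5 and an oxidation in which C5–OH is the only secondary alcohol.

27 to 26 and 24, then 26 to 25, then 25 to 22 and 24: the ester C–O bond at C6 is cut, O6 is returned to its benzylic ether, and the ester C–O bond at C8 is cut. The two acylations are kept apart on purpose: the allylic C8 hydroxyl is esterified first, so that the quinone that frees O6 meets no free allylic alcohol, and each acylation then has a single secondary hydroxyl to address. The forward steps must be an oxidative ether cleavage that spares two alkenes and an allylic ester, and a forcing but non-isomerising acylation of the hindered C6 hydroxyl.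

24 to 23: the anhydride C–O bond of the acyl donor is cut. One batch of 24 serves all three esterifications, and the Z double bond never meets a nucleophilic catalyst. The forward step only has to avoid isomerising conditions.

22 to 21 to 20 to 19 to 17: the C8–H bond (hydride), the C7=C14 bond (methylene transfer) and the C8–O bond (enolate oxidation) are cut in turn. C8 cannot be controlled from the ring, so it is set by a reagent-controlled reduction of the C8 ketone flanked by the 2-substituted vinyl group. The oxygen is introduced at the ketone stage because an allylic oxidation would attack C10=C11. This requires regioselective enolisation toward C8, methylenation of a hindered α-ketol and careful handling of a β,γ-unsaturated enone.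

17 to 16 to 13 and 14 (through 15): the C7–C8 bond is cut, which separates the ring from the six-carbon chain. The forward addition must be faster than enolisation of a β-alkoxy aldehyde.

13 to 12 to 11 to 10: the oxidation level of C7 is adjusted and the acetonide is traced back to the carbonate. Lactone and carbonate cannot be distinguished by a carbon nucleophile, so both are reduced at once and C7 is re-oxidised. The gain is a monocyclic, fully differentiated polyol (O2/O3 ketal, O4 free tertiary, O5 silyl, O6 benzylic).

10 to 9 to 7 (through 8): the C5–O and C6–H bonds are cut. Hydration of the enol ether in the anti-Markovnikov sense places the oxygen on C5 and the hydrogen on C6 from the same face. The bicycle must make that face the one next to the lactone bridge.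

7 to 5 and 6: the C1–C2 and C3–C4 bonds are cut (the key disconnection). The ring and four contiguous stereocentres fall back to a flat pyranone and a symmetrical alkene. The forward step needs endo selectivity, no loss of CO2, and a handle for the absolute configuration, which the chiral ether in 5 supplies by making the adducts diastereomers.

5 to 2 and 3 (through 4), then 2 to 1: the vinylic C4–O bond and then the C4–Br bond are cut. The ether is made by substitution at the pyranone so that the stereocentre of 3 is never a reaction centre.

## Other disconnections considered

Alternative 1: The cut is the ring bond C3–C4, with C3 returned to C5: the cyclohexanone is traced back to the 1-acetylcyclopentanol A1, in which C4 and its methyl form an acetyl group on the carbinol carbon C5. In the forward sense KOt-Bu would induce an α-ketol rearrangement: C3 shifts from C5 to the acetyl carbon, C5 becomes the ketone and C4 the tertiary carbinol, giving A2. In its favour, ring strain is released and the chain stereocentres can be in place beforehand. The C4 carbinol/C5 ketone pair also arrives directly at its final oxidation level, whereas the chosen plan needs a hydroboration, a protecting group on O5 and a late oxidation; on this point the alternative is the better. Against it here, A1 already holds four contiguous stereocentres on a cyclopentane that must itself be made in enantiopure form, so the rearrangement simplifies little. Either ring bond at C5 (to C3 or to C6) could migrate, and the configuration at C4 depends on the geometry of the alkoxide–carbonyl pair at the moment of the shift. The product is itself an α-ketol, so the equilibrium need not lie on one side, and strong base next to the C6 silyl ether and the C1 methine invites elimination. In comparison, the cycloaddition of the chosen plan makes the ring and four stereocentres in one stereospecific step, where the ring expansion creates one stereocentre under thermodynamic and chelation control. In step count the alternative is expected to be longer up to A1 and equal afterwards, since ester installation and epoxidation would be the same.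

Alternative 2: The cut is the ring bond C2–C3: the ring is opened to the 1,6-dialdehyde A3, whose two formyl carbons are C2 and C3. In the forward sense SmI2 would couple them reductively (pinacol coupling through ketyl radicals held on samarium) and close the six-membered ring as the cis-diol A4. In its favour, this ring closure is a dependable way to a cis-1,2-diol, and it delivers the C2/C3 diol free with O5 and O6 already carrying different groups, which equals the differentiation reached in the chosen plan. All stereocentres of A3 can come from established acyclic asymmetric reactions, so absolute configuration needs no separation of diastereomers; on this point the alternative is the better. Against it here, A3 carries an α-hydroxy aldehyde on a quaternary carbon and a β-alkoxy aldehyde, both prone to retro-aldol and elimination. The centres C1, C4, C5, C6 and C8 have to be assembled one after another in an open chain. The facial sense of the new diol relative to C1 and C4 rests on conformational preference and not on a stereospecific event. In comparison, the chosen plan forms two ring bonds and four centres at once by orbital-symmetry control, against one bond and two centres by chelate control. The alternative is expected to cost clearly more steps before the ring exists and about the same after it.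

Alternative 3: The cut is the ring bond C1–C2, with the double bond moved back from C7=C14 to C1=C7: the ring is opened to the aldehyde A5 (formyl carbon C2, trisubstituted alkene C1=C7 bearing C14 as a methyl). In the forward sense a chelating Lewis acid (MgBr2·OEt2 or SnCl4) would hold the aldehyde and the α-alkoxy group on C3 and promote an intramolecular carbonyl-ene reaction that forms C1–C2, transfers a hydrogen from C14 and gives the cyclohexanol A6. In its favour, ring, exocyclic methylene and the C2 hydroxyl arise in one step; O2 emerges alone and unprotected, already distinguished from O3, and no ketone methylenation next to two β-oxygens is needed. On both points the alternative is the better. The trans relation of C1 and C2 is the one such cyclisations normally deliver, which equals the control of the chosen plan at these two centres. Against it here, the ene donor has a second allylic hydrogen at C8, next to an oxygen, so that hydrogen transfer from the wrong side competes. The alkene geometry of A5 must be controlled, and strong Lewis acids threaten the acetonide, the silyl ethers and the benzylic ether. A5 again needs five stereocentres built in an open chain. In comparison, the ene step sets two centres under chelation control and the cycloaddition four by stereospecific suprafacial addition. The ene route saves steps after the ring closure but is expected to lose more before it.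

Key step: step 3

Remark on conventions: ring carbons are numbered C1 (bears the chain), C2, C3, C4 (bears CH3), C5, C6 and the chain C7 (bears methylene C14), C8, C9, C10, C11 in all compounds; "top face" is the ring face that carries C7 on C1, "bottom face" the other; MPE = (1S)-1-(4-methoxyphenyl)ethyl, TBS = tert-butyldimethylsilyl, Ang = (Z)-2-methylbut-2-enoyl (angeloyl).
Assumption: (S)-1-(4-methoxyphenyl)ethanol, the (R)-CBS oxazaborolidine and the D-fructose-derived epoxidation ketone are taken as commercial materials.

## Steps

Step 1
Reactants: 1 triacetic acid lactone (4-hydroxy-6-methyl-2H-pyran-2-one)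
Product: 2 4-bromo-6-methyl-2H-pyran-2-one
Conditions: n-Bu4NBr, P2O5, toluene, 100 °C
Reagents that add atoms: tetrabutylammonium bromide, CCCC[N+](CCCC)(CCCC)CCCC.[Br-]
Why: Deoxybromination of a vinylogous carboxylic acid: P2O5 turns the C4 hydroxyl into a phosphate leaving group and bromide substitutes by addition–elimination at C4; no stereocentre is involved.

Step 2
Reactants: 2 4-bromo-6-methyl-2H-pyran-2-one; 3 (S)-1-(4-methoxyphenyl)ethanol
Product: 5 4-[(1S)-1-(4-methoxyphenyl)ethoxy]-6-methyl-2H-pyran-2-one, via sodium alkoxide 4 (not isolated)
Conditions: 3, NaH, THF, 0 °C; then 2, 0 °C → rt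
Reagents that add atoms: none
Why: Nucleophilic vinylic substitution (addition–elimination) of the alkoxide at C4 of the 4-halopyranone, a vinylogous acyl bromide; the carbinol C–O bond of 3 is never broken, so the (S) centre is carried over unchanged, which a Mitsunobu etherification of this easily ionised benzylic alcohol could not guarantee.

Step 3
Reactants: 5 4-[(1S)-1-(4-methoxyphenyl)ethoxy]-6-methyl-2H-pyran-2-one; 6 vinylene carbonate
Product: 7 endo bridged-lactone cycloadduct (2-oxabicyclo[2.2.2]oct-5-en-3-one: C7(=O)–O–C4 bridge on the top face; O2/O3 cyclic carbonate on the bottom face syn to C5=C6; C4 methyl; C6 O-MPE enol ether), single diastereomer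
Conditions: 6 (5 equiv), 2,6-di-tert-butyl-4-methylphenol (cat.), CH2Cl2, 12 kbar, 40 °C, 72 h; then separation of the two endo diastereomers (SiO2, crystallisation)
Reagents that add atoms: none
Why: Proposed new method: a concerted, suprafacial [4+2] cycloaddition between the diene C3=C4–C5=C6 of the pyranone and the double bond of 6; the closest known type is the thermal or high-pressure Diels–Alder reaction of 2-pyranones with alkenes and enol ethers that stops at the bridged lactone, here extended to a 4-alkoxy-6-methylpyranone paired with a 1,2-dioxygenated alkene. The carbocycle C1–C6 closes in this step by simultaneous formation of C1–C2 and C3–C4 as a boat, the third bridge C7(=O)–O–C4 being the ester group of the pyranone itself. C1 and C4 are set together because the bridge can span only one face, C2 and C3 are cis because the dienophile adds suprafacially, and their position anti to the lactone bridge (syn to C5=C6) follows from the endo transition state, which is the more compact one and is therefore favoured by pressure. The step needs endo over exo selectivity and retention of CO2; the compact endo transition state and the use of 12 kbar at 40 °C in place of heat should secure both, and regiochemistry does not arise because 6 is symmetrical. The absolute configuration is not left to a catalyst: the (S) centre of the ether makes the two endo adducts diastereomers whatever facial bias it exerts, and the isomer with the C1–C4 configuration of 32 is to be separated and its assignment secured by X-ray analysis against the known centre.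

Step 4
Reactants: 7 endo bridged-lactone cycloadduct
Product: 9 C5 alcohol of the bridged lactone carbonate (5-OH top; 6-H top; 6-O-MPE bottom), via C5 alkylborane 8 (not isolated)
Conditions: BH3·THF, THF, 0 °C → rt; then NaBO3·4H2O, H2O, rt
Reagents that add atoms: sodium perborate, [Na+].[Na+].O[B-]1(O)OO[B-](O)(O)OO1
Why: Hydroboration–oxidation of an enol ether: boron goes to C5, the β-carbon that is both the more electron-rich and the less substituted one, and syn addition takes place on the face next to the flat lactone bridge because the endo carbonate covers the other; oxidation with retention gives C5–OH on the top face and, since hydrogen has entered C6 from the same side, the C6 oxygen on the bottom face as in 32. Perborate is chosen because alkaline peroxide would cleave carbonate and lactone.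

Step 5
Reactants: 9 C5 alcohol of the bridged lactone carbonate
Product: 10 C5 O-TBS ether of 9
Conditions: TBSOTf, 2,6-lutidine, CH2Cl2, −78 → 0 °C
Reagents that add atoms: tert-butyldimethylsilyl triflate, CC(C)(C)[Si](C)(C)OS(=O)(=O)C(F)(F)F
Why: Silyl ether formation with the triflate, needed for a secondary hydroxyl next to the quaternary C4; the group marks O5 as the future ketone oxygen and keeps it apart from O2/O3 (later acetonide) and O6 (MPE ether).

Step 6
Reactants: 10 C5 O-TBS ether of 9
Product: 11 cyclohexane tetraol (C1 CH2OH = C7 top; 2-OH and 3-OH bottom; 4-OH top with 4-CH3; 5-OTBS top; 6-O-MPE bottom)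
Conditions: LiAlH4, THF, 0 °C → rt; aq. potassium sodium tartrate (KNaC4H4O6) work-up
Reagents that add atoms: none
Why: Hydride reduction of both acyl groups at once: the lactone gives the C7 primary alcohol and the C4 tertiary alcohol, the carbonate gives the C2/C3 diol and its carbon leaves as methanol; silyl and benzylic ethers are inert, and no stereocentre is touched because C1 is a non-enolisable bridgehead until the ring is open.

Step 7
Reactants: 11 cyclohexane tetraol
Product: 12 2,3-O-isopropylidene derivative of 11 (C7-OH and 4-OH free)
Conditions: Me2C(OMe)2, pyridinium p-toluenesulfonate (cat.), acetone, rt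
Reagents that add atoms: 2,2-dimethoxypropane, COC(C)(C)OC
Why: Acid-catalysed ketalisation under thermodynamic control: only O2 and O3 are cis-vicinal and free (O4 is trans to O3, O5 is silylated), and the five-membered dioxolane is favoured over a dioxane that would include the primary hydroxyl; the mild pyridinium acid spares the benzylic and silyl ethers.

Step 8
Reactants: 12 2,3-O-isopropylidene derivative of 11
Product: 13 C7 aldehyde (C1–CHO; other groups as in 12)
Conditions: Dess–Martin periodinane, NaHCO3, CH2Cl2, 0 °C → rt
Reagents that add atoms: none
Why: Dess–Martin oxidation of the only oxidisable hydroxyl (the tertiary one is inert); the bicarbonate buffer and direct use of the crude aldehyde limit β-elimination of O2 or O6.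

Step 9
Reactants: 13 C7 aldehyde; 14 5-bromo-2-methylpent-2-ene
Product: 16 C7 secondary alcohol carrying C8–C11 as a 4-methylpent-3-enyl chain (both C7 epimers), via Grignard reagent 15 (not isolated)
Conditions: 14, Mg, THF, rt; then 13 (3 equiv of 15), THF, −78 → −20 °C; aq. NH4Cl
Reagents that add atoms: none
Why: Grignard addition to the aldehyde forms the C7–C8 bond; one equivalent is consumed by the C4 hydroxyl and low temperature favours addition over enolisation; the new carbinol centre at C7 is of no consequence because it is oxidised in step 10.

Step 10
Reactants: 16 C7 secondary alcohol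
Product: 17 C7 ketone (C1–C(=O)–CH2CH2CH=C(CH3)2)
Conditions: Dess–Martin periodinane, NaHCO3, CH2Cl2, rt
Reagents that add atoms: none
Why: Dess–Martin oxidation of the secondary C7 alcohol under neutral, buffered conditions, which do not enolise the product toward C1.

Step 11
Reactants: 17 C7 ketone
Product: 19 8-hydroxy-7-ketone (both C8 epimers), via potassium enolate 18 (not isolated)
Conditions: KN(SiMe3)2 (2.2 equiv), THF, −78 °C; then 3-phenyl-2-(phenylsulfonyl)oxaziridine, −78 °C; aq. NH4Cl
Reagents that add atoms: 3-phenyl-2-(phenylsulfonyl)oxaziridine, O=S(=O)(c1ccccc1)N1OC1c1ccccc1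
Why: Enolate hydroxylation with an N-sulfonyloxaziridine (Davis oxidation): the bulky amide base removes a proton from the unhindered C8 methylene and not from the C1 methine, and the potassium enolate is oxidised at C8; both C8 epimers are accepted because the centre is reset in steps 13 and 14, and an allylic oxidation is avoided since it would attack the C10=C11 unit first.

Step 12
Reactants: 19 8-hydroxy-7-ketone
Product: 20 7(14)-methylene-8-ol (both C8 epimers)
Conditions: Ph3PCH3Br, KOt-Bu (excess ylide), THF, 0 °C → rt
Reagents that add atoms: methyltriphenylphosphonium bromide, C[P+](c1ccccc1)(c1ccccc1)c1ccccc1.[Br-]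
Why: Wittig methylenation; the α-ketol reacts as its alkoxide, which suppresses enolisation on the C8 side, and an excess of the small non-stabilised ylide is used so that addition to the hindered C7 carbonyl outruns deprotonation at C1.

Step 13
Reactants: 20 7(14)-methylene-8-ol
Product: 21 7(14)-methylene-8-ketone (enone C14=C7–C8=O)
Conditions: Dess–Martin periodinane, NaHCO3, CH2Cl2, 0 °C
Reagents that add atoms: none
Why: Dess–Martin oxidation of the allylic alcohol to the enone (the tertiary C4 hydroxyl is inert); buffered, cold conditions keep the doubly activated C9 methylene from moving the C10=C11 bond into conjugation.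

Step 14
Reactants: 21 7(14)-methylene-8-ketone
Product: 22 (8S)-7(14)-methylene-8-ol
Conditions: (R)-1-methyl-3,3-diphenyltetrahydro-1H,3H-pyrrolo[1,2-c][1,3,2]oxazaborole ((R)-Me-CBS, 0.5 equiv), catecholborane, CH2Cl2, −78 °C
Reagents that add atoms: none
Why: Corey–Bakshi–Shibata reduction: the 2-substituted alkenyl group (C7) acts as the large substituent and the C9 methylene as the small one, so the (R) catalyst delivers hydride to the face that gives the (8S) alcohol independently of the ring; catecholborane at −78 °C reduces the carbonyl in the 1,2 sense without hydroborating either alkene.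

Step 15
Reactants: 23 angelic acid ((Z)-2-methylbut-2-enoic acid)
Product: 24 angelic 2,4,6-trichlorobenzoic anhydride
Conditions: 2,4,6-Cl3C6H2COCl, Et3N, toluene, 0 °C → rt; filtration of Et3NHCl; kept cold as a toluene solution under argon
Reagents that add atoms: 2,4,6-trichlorobenzoyl chloride, O=C(Cl)c1c(Cl)cc(Cl)cc1Cl
Why: Mixed anhydride formation by O-acylation of the triethylammonium carboxylate with the hindered aroyl chloride (first half of the Yamaguchi protocol); only the carboxyl oxygen reacts, so the Z double bond is not touched. One filtered batch serves steps 16, 18 and 22.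

Step 16
Reactants: 22 (8S)-7(14)-methylene-8-ol; 24 angelic 2,4,6-trichlorobenzoic anhydride
Product: 25 (8S)-8-O-angeloyl derivative of 22 (6-O-MPE, 5-OTBS, 2,3-acetonide and free 4-OH kept)
Conditions: 24 (2 equiv), Et3N, toluene, 70 °C
Reagents that add atoms: none
Why: Yamaguchi-type esterification with the preformed mixed anhydride and no nucleophilic catalyst, the standard way to transfer the angeloyl group without Z to E isomerisation: the alcohol attacks the angeloyl carbonyl because the aryl carbonyl is screened by two ortho chlorines. The allylic C8 hydroxyl is the only secondary hydroxyl present and the tertiary C4 hydroxyl does not react; the ester also masks the allylic alcohol against the quinone of step 17.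

Step 17
Reactants: 25 (8S)-8-O-angeloyl derivative of 22
Product: 26 (8S)-8-O-angeloyl 4,6-diol (O-MPE removed; 2,3-acetonide and 5-OTBS kept)
Conditions: DDQ, CH2Cl2/pH 7 phosphate buffer, 0 °C
Reagents that add atoms: none
Why: Oxidative cleavage of the electron-rich benzylic ether by DDQ (hydride abstraction, then hydrolysis of the oxocarbenium ion); the auxiliary leaves as 4-methoxyacetophenone, while the silyl ether, the acetonide, both alkenes and the allylic ester are expected to survive in the buffered two-phase medium.

Step 18
Reactants: 26 (8S)-8-O-angeloyl 4,6-diol; 24 angelic 2,4,6-trichlorobenzoic anhydride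
Product: 27 6,8-di-O-angeloyl derivative (2,3-acetonide, 5-OTBS and free 4-OH kept)
Conditions: 24 (3 equiv), Et3N, toluene, 80 °C
Reagents that add atoms: none
Why: Esterification by the mixed anhydride method of step 16; the C6 hydroxyl is the only secondary hydroxyl left, so the forcing temperature it needs (it lies between C1 and the silylated O5) cannot cause over-acylation, the tertiary C4 hydroxyl being inert.

Step 19
Reactants: 27 6,8-di-O-angeloyl derivative
Product: 28 5-hydroxy di-angelate (TBS removed)
Conditions: HF·pyridine, pyridine, THF, 0 °C → rt
Reagents that add atoms: none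
Why: Fluoride-mediated desilylation under acidic buffering, chosen over basic fluoride so that the C6 angelate does not migrate to the liberated neighbouring O5; acetonide, esters and alkenes tolerate the reagent.

Step 20
Reactants: 28 5-hydroxy di-angelate
Product: 29 5-ketone di-angelate (2,3-acetonide kept)
Conditions: Dess–Martin periodinane, NaHCO3, CH2Cl2, rt
Reagents that add atoms: none
Why: Dess–Martin oxidation; C5–OH is at this point the only secondary hydroxyl, so the ketone appears only after O6 is esterified and while O3 is still masked, which avoids both a free enolisable α-ketol at C5/C6 and competition from C3–OH.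

Step 21
Reactants: 29 5-ketone di-angelate
Product: 30 2,3-diol 5-ketone di-angelate
Conditions: AcOH/H2O (4:1), 45 °C
Reagents that add atoms: none
Why: Acid hydrolysis of the isopropylidene acetal with aqueous acetic acid, weak enough to leave the trisubstituted alkene, the allylic ester and the tertiary α-ketol alone; it is placed before the epoxidation because the oxirane would not survive it.

Step 22
Reactants: 30 2,3-diol 5-ketone di-angelate; 24 angelic 2,4,6-trichlorobenzoic anhydride
Product: 31 2,6,8-tri-O-angeloyl 10,11-alkene (10,11-deoxy-32)
Conditions: 24 (1.2 equiv), Et3N, toluene, 70 °C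
Reagents that add atoms: none
Why: Site-selective esterification by the mixed anhydride method of step 16: the C2 hydroxyl is equatorial, whereas the C3 hydroxyl is axial and neopentyl (next to the quaternary C4) and the C4 hydroxyl is tertiary, so a small excess of acylating agent is expected to go to O2.

Step 23
Reactants: 31 2,6,8-tri-O-angeloyl 10,11-alkene
Product: 32 CNP0313777.1 (target)
Conditions: 1,2:4,5-di-O-isopropylidene-β-D-erythro-2,3-hexodiulo-2,6-pyranose (0.3 equiv), Oxone (2KHSO5·KHSO4·K2SO4), K2CO3, n-Bu4NHSO4, Na2B4O7 buffer, MeCN/CH2(OMe)2/H2O, 0 °C
Reagents that add atoms: potassium peroxymonosulfate, [K+].[O-]S(=O)(=O)OO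
Why: Shi asymmetric epoxidation: the chiral dioxirane formed from the D-fructose-derived ketone and KHSO5 transfers oxygen through a spiro transition state to the electron-rich trisubstituted C10=C11 bond and gives the (10R) oxirane by catalyst control; the hindered, ester-deactivated C7=C14 bond and the three conjugated angelate double bonds are much less nucleophilic.

## Compound list

1 | triacetic acid lactone (4-hydroxy-6-methyl-2H-pyran-2-one) | CC1=CC(O)=CC(=O)O1 | starting material
2 | 4-bromo-6-methyl-2H-pyran-2-one | CC1=CC(Br)=CC(=O)O1 | intermediate
3 | (S)-1-(4-methoxyphenyl)ethanol | C[C@H](O)c1ccc(OC)cc1 | starting material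
4 | sodium (S)-1-(4-methoxyphenyl)ethoxide | C[C@H]([O-])c1ccc(OC)cc1.[Na+] | intermediate
5 | 4-[(1S)-1-(4-methoxyphenyl)ethoxy]-6-methyl-2H-pyran-2-one (diene) | CC1=CC(O[C@@H](C)c2ccc(OC)cc2)=CC(=O)O1 | intermediate
6 | vinylene carbonate | O=C1OC=CO1 | starting material
7 | endo bridged-lactone cycloadduct (C7 lactone bridge top; O2/O3 carbonate bottom; C5=C6 enol ether with O-MPE on C6) | O=C3[C@H]1[C@@H]2OC(=O)O[C@@H]2[C@@](C)(O3)C=C1O[C@@H](C)c1ccc(OC)cc1 | intermediate
8 | C5 alkylborane of 7 (BH2 on the top face of C5; H on the top face of C6) | O=C3[C@H]1[C@@H]2OC(=O)O[C@@H]2[C@@](C)(O3)[C@@H](B)[C@@H]1O[C@@H](C)c1ccc(OC)cc1 | intermediate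
9 | C5 alcohol of the bridged lactone carbonate (5-OH top; 6-O-MPE bottom) | O=C3[C@H]1[C@@H]2OC(=O)O[C@@H]2[C@@](C)(O3)[C@@H](O)[C@@H]1O[C@@H](C)c1ccc(OC)cc1 | intermediate
10 | C5 O-TBS ether of 9 | O=C3[C@H]1[C@@H]2OC(=O)O[C@@H]2[C@@](C)(O3)[C@@H](O[Si](C)(C)C(C)(C)C)[C@@H]1O[C@@H](C)c1ccc(OC)cc1 | intermediate
11 | cyclohexane tetraol (C7H2OH on C1 top; 2-OH, 3-OH bottom; 4-OH top; 5-OTBS top; 6-O-MPE bottom) | OC[C@H]1[C@H](O)[C@H](O)[C@@](C)(O)[C@@H](O[Si](C)(C)C(C)(C)C)[C@@H]1O[C@@H](C)c1ccc(OC)cc1 | intermediate
12 | 2,3-O-isopropylidene derivative of 11 | OC[C@H]1[C@@H]2OC(C)(C)O[C@@H]2[C@@](C)(O)[C@@H](O[Si](C)(C)C(C)(C)C)[C@@H]1O[C@@H](C)c1ccc(OC)cc1 | intermediate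
13 | C7 aldehyde | O=C[C@H]1[C@@H]2OC(C)(C)O[C@@H]2[C@@](C)(O)[C@@H](O[Si](C)(C)C(C)(C)C)[C@@H]1O[C@@H](C)c1ccc(OC)cc1 | intermediate
14 | 5-bromo-2-methylpent-2-ene | CC(C)=CCCBr | starting material
15 | 4-methylpent-3-enylmagnesium bromide | CC(C)=CCC[Mg]Br | intermediate
16 | C7 secondary alcohol with 4-methylpent-3-enyl chain (both C7 epimers) | CC(C)=CCCC(O)[C@H]1[C@@H]2OC(C)(C)O[C@@H]2[C@@](C)(O)[C@@H](O[Si](C)(C)C(C)(C)C)[C@@H]1O[C@@H](C)c1ccc(OC)cc1 | intermediate
17 | C7 ketone | CC(C)=CCCC(=O)[C@H]1[C@@H]2OC(C)(C)O[C@@H]2[C@@](C)(O)[C@@H](O[Si](C)(C)C(C)(C)C)[C@@H]1O[C@@H](C)c1ccc(OC)cc1 | intermediate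
18 | dipotassium salt of 17: (Z)-enolate C7(O−)=C8 and C4 alkoxide | CC(C)=CC/C=C(\[O-])[C@H]1[C@@H]2OC(C)(C)O[C@@H]2[C@@](C)([O-])[C@@H](O[Si](C)(C)C(C)(C)C)[C@@H]1O[C@@H](C)c1ccc(OC)cc1.[K+].[K+] | intermediate
19 | 8-hydroxy-7-ketone (both C8 epimers) | CC(C)=CCC(O)C(=O)[C@H]1[C@@H]2OC(C)(C)O[C@@H]2[C@@](C)(O)[C@@H](O[Si](C)(C)C(C)(C)C)[C@@H]1O[C@@H](C)c1ccc(OC)cc1 | intermediate
20 | 7(14)-methylene-8-ol (both C8 epimers) | CC(C)=CCC(O)C(=C)[C@H]1[C@@H]2OC(C)(C)O[C@@H]2[C@@](C)(O)[C@@H](O[Si](C)(C)C(C)(C)C)[C@@H]1O[C@@H](C)c1ccc(OC)cc1 | intermediate
21 | 7(14)-methylene-8-ketone (enone) | CC(C)=CCC(=O)C(=C)[C@H]1[C@@H]2OC(C)(C)O[C@@H]2[C@@](C)(O)[C@@H](O[Si](C)(C)C(C)(C)C)[C@@H]1O[C@@H](C)c1ccc(OC)cc1 | intermediate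
22 | (8S)-7(14)-methylene-8-ol | C=C([C@H]1[C@@H]2OC(C)(C)O[C@@H]2[C@@](C)(O)[C@@H](O[Si](C)(C)C(C)(C)C)[C@@H]1O[C@@H](C)c1ccc(OC)cc1)[C@H](CC=C(C)C)O | intermediate
23 | angelic acid ((Z)-2-methylbut-2-enoic acid) | C/C=C(/C)C(=O)O | starting material
24 | angelic 2,4,6-trichlorobenzoic anhydride | C/C=C(/C)C(=O)OC(=O)c1c(Cl)cc(Cl)cc1Cl | intermediate
25 | (8S)-8-O-angeloyl derivative of 22 (6-O-MPE; 5-OTBS; 2,3-acetonide; 4-OH) | C=C([C@H]1[C@@H]2OC(C)(C)O[C@@H]2[C@@](C)(O)[C@@H](O[Si](C)(C)C(C)(C)C)[C@@H]1O[C@@H](C)c1ccc(OC)cc1)[C@H](CC=C(C)C)OC(=O)/C(C)=C\C | intermediate
26 | (8S)-8-O-angeloyl 4,6-diol (2,3-acetonide; 5-OTBS) | C=C([C@H]1[C@@H]2OC(C)(C)O[C@@H]2[C@@](C)(O)[C@@H](O[Si](C)(C)C(C)(C)C)[C@@H]1O)[C@H](CC=C(C)C)OC(=O)/C(C)=C\C | intermediate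
27 | 6,8-di-O-angeloyl derivative (2,3-acetonide; 5-OTBS; 4-OH) | C=C([C@H]1[C@@H]2OC(C)(C)O[C@@H]2[C@@](C)(O)[C@@H](O[Si](C)(C)C(C)(C)C)[C@@H]1OC(=O)/C(C)=C\C)[C@H](CC=C(C)C)OC(=O)/C(C)=C\C | intermediate
28 | 5-hydroxy di-angelate (5-OH top) | C=C([C@H]1[C@@H]2OC(C)(C)O[C@@H]2[C@@](C)(O)[C@@H](O)[C@@H]1OC(=O)/C(C)=C\C)[C@H](CC=C(C)C)OC(=O)/C(C)=C\C | intermediate
29 | 5-ketone di-angelate (2,3-acetonide) | C=C([C@H]1[C@@H]2OC(C)(C)O[C@@H]2[C@@](C)(O)C(=O)[C@@H]1OC(=O)/C(C)=C\C)[C@H](CC=C(C)C)OC(=O)/C(C)=C\C | intermediate
30 | 2,3-diol 5-ketone di-angelate | C=C([C@H]1[C@H](O)[C@H](O)[C@@](C)(O)C(=O)[C@@H]1OC(=O)/C(C)=C\C)[C@H](CC=C(C)C)OC(=O)/C(C)=C\C | intermediate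
31 | 2,6,8-tri-O-angeloyl 10,11-alkene (10,11-deoxy-32) | C=C([C@H]1[C@H](OC(=O)/C(C)=C\C)[C@H](O)[C@@](C)(O)C(=O)[C@@H]1OC(=O)/C(C)=C\C)[C@H](CC=C(C)C)OC(=O)/C(C)=C\C | intermediate
32 | CNP0313777.1 | C=C([C@H]1[C@H](OC(=O)/C(C)=C\C)[C@H](O)[C@@](C)(O)C(=O)[C@@H]1OC(=O)/C(C)=C\C)[C@H](C[C@H]1OC1(C)C)OC(=O)/C(C)=C\C | target

## Step count and least certain steps

Total step count: 23. Longest linear sequence: 22 steps (1 to 32 through steps 1–14 and 16–23). Step 15 is a one-step branch that supplies 24, and the other starting materials (3, 6, 14) enter without steps of their own.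

Step 3 (key step, carries the label). The most likely failure is a cycloaddition that is too slow, because a donor-substituted pyranone meets an alkene that is neither clearly electron-poor nor electron-rich; forcing it with heat would cause loss of CO2 from the adduct and aromatisation. The second risk is poor endo/exo discrimination or co-elution of the two endo diastereomers. Fallback with known chemistry, setting out from 5: bromination at C3 with N-bromosuccinimide (MeCN, rt, dark) would give 3-bromo-4-[(1S)-1-(4-methoxyphenyl)ethoxy]-6-methyl-2H-pyran-2-one F1. 3-Bromo-2-pyranones are ambiphilic dienes whose thermal cycloadditions to alkenes (toluene, 90 °C, no pressure) stop at the bridged lactone, so heating F1 with 6 should give the C1-bromo cycloadduct F2. Radical reduction (Bu3SnH, Et3B, air, toluene, 0 °C → rt) would remove the bridgehead bromine, whose replacement by hydrogen cannot change the configuration fixed by the bicycle. The sequence comes back to the route at 7, with the same separation of diastereomers.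

Step 2. The alkoxide may attack C2 or C6 of the pyranone (ring opening) or deprotonate the 6-methyl group instead of substituting at C4. Fallback, setting out from 1 and coming back at 5: Mitsunobu etherification of 1 with (R)-1-(4-methoxyphenyl)ethanol (PPh3, diisopropyl azodicarboxylate, THF, 0 °C), which activates the alcohol instead of the pyranone and forms the (S) ether by inversion. It makes no new compound (F0). Any erosion of optical purity by partial ionisation of the benzylic centre would have to be removed by crystallisation of 5 or 7.

Step 12. Enolisation toward C1 with β-elimination of O2 or O6, or base-induced isomerisation of the α-ketol, may outrun ylide addition to the hindered C7 carbonyl. Fallback, setting out from 19: silylation of the C8 hydroxyl (Et3SiCl, imidazole, CH2Cl2) to the C8 triethylsilyl ether F3, then non-basic methylenation with the titanium alkylidene from Cp2TiMe2 (toluene, 70 °C) to the methylene compound F4, then selective removal of the triethylsilyl group (HF·pyridine, pyridine, THF, 0 °C). The sequence comes back to the route at 20.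

Step 18. Acylation of the C6 hydroxyl, wedged between C1 and the silylated O5, may stay incomplete, and prolonged heating may isomerise the angeloyl group from Z to E. Fallback, setting out from 26: esterification of the C6 hydroxyl with the small, sp3-hybridised 2-[bis(2,2,2-trifluoroethoxy)phosphoryl]propanoic acid (EDC·HCl, DMAP, CH2Cl2) to the 6-phosphonopropanoate F5, then Still–Gennari olefination with acetaldehyde (KN(SiMe3)2, 18-crown-6, THF, −78 °C), which builds the (Z)-2-methylbut-2-enoate on the substrate. The sequence comes back to the route at 27.

Step 22. Site selectivity between the C2 and C3 hydroxyls may be insufficient, and at 70 °C with amine base acyl migration or rearrangement of the tertiary α-ketol may set in. Fallback, setting out from 30: formation of the 2,3-O-dibutylstannylene acetal F6 (Bu2SnO, toluene, reflux with removal of water), which activates the equatorial oxygen O2, then acylation with 24 at rt. The sequence comes back to the route at 31.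

Step 23. In the basic buffer the C2 angelate may migrate to O3 or the α-acyloxy ketone may enolise before the epoxidation is complete. Fallback, setting out from 31: epoxidation with mCPBA and solid NaHCO3 in CH2Cl2 at 0 °C, which avoids aqueous base but gives up catalyst control, so that 32 would form together with its (10S) epimer F7 and the two would be separated by preparative HPLC. The sequence ends at 32.

## Further compounds

F1 | step 3 | 3-bromo-4-[(1S)-1-(4-methoxyphenyl)ethoxy]-6-methyl-2H-pyran-2-one | CC1=CC(O[C@@H](C)c2ccc(OC)cc2)=C(Br)C(=O)O1
F2 | step 3 | C1-bromo analogue of cycloadduct 7 (bromine on the bridgehead C1) | O=C3[C@@]1(Br)[C@@H]2OC(=O)O[C@@H]2[C@@](C)(O3)C=C1O[C@@H](C)c1ccc(OC)cc1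
F0 | step 2 | none | none
F3 | step 12 | C8 triethylsilyl ether of 19 (both C8 epimers) | CC(C)=CCC(O[Si](CC)(CC)CC)C(=O)[C@H]1[C@@H]2OC(C)(C)O[C@@H]2[C@@](C)(O)[C@@H](O[Si](C)(C)C(C)(C)C)[C@@H]1O[C@@H](C)c1ccc(OC)cc1
F4 | step 12 | C8 triethylsilyl ether of 20 (both C8 epimers) | CC(C)=CCC(O[Si](CC)(CC)CC)C(=C)[C@H]1[C@@H]2OC(C)(C)O[C@@H]2[C@@](C)(O)[C@@H](O[Si](C)(C)C(C)(C)C)[C@@H]1O[C@@H](C)c1ccc(OC)cc1
F5 | step 18 | 6-O-{2-[bis(2,2,2-trifluoroethoxy)phosphoryl]propanoyl} derivative of 26 | C=C([C@H]1[C@@H]2OC(C)(C)O[C@@H]2[C@@](C)(O)[C@@H](O[Si](C)(C)C(C)(C)C)[C@@H]1OC(=O)C(C)P(=O)(OCC(F)(F)F)OCC(F)(F)F)[C@H](CC=C(C)C)OC(=O)/C(C)=C\C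
F6 | step 22 | 2,3-O-dibutylstannylene acetal of 30 | C=C([C@H]1[C@@H]2O[Sn](CCCC)(CCCC)O[C@@H]2[C@@](C)(O)C(=O)[C@@H]1OC(=O)/C(C)=C\C)[C@H](CC=C(C)C)OC(=O)/C(C)=C\C
F7 | step 23 | (10S) epimer of 32 | C=C([C@H]1[C@H](OC(=O)/C(C)=C\C)[C@H](O)[C@@](C)(O)C(=O)[C@@H]1OC(=O)/C(C)=C\C)[C@H](C[C@@H]1OC1(C)C)OC(=O)/C(C)=C\C
A1 | alternative 1 | 1-acetylcyclopentanol precursor (ring C1, C2, C3, C5, C6; acetyl = C4 with its methyl on the carbinol carbon C5; carbinol configuration left open) | C=C([C@H]1[C@@H]2OC(C)(C)O[C@@H]2C(O)(C(C)=O)[C@@H]1O[Si](C)(C)C(C)(C)C)[C@H](CC=C(C)C)O[Si](C)(C)C(C)(C)C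
A2 | alternative 1 | ring-enlarged 4-hydroxy-4-methylcyclohexan-5-one | C=C([C@H]1[C@@H]2OC(C)(C)O[C@@H]2[C@@](C)(O)C(=O)[C@@H]1O[Si](C)(C)C(C)(C)C)[C@H](CC=C(C)C)O[Si](C)(C)C(C)(C)C
A3 | alternative 2 | open-chain 1,6-dialdehyde (formyl carbons C2 and C3) | C=C([C@@H](C=O)[C@@H](OCc1ccc(OC)cc1)[C@H](O[Si](CC)(CC)CC)[C@](C)(O)C=O)[C@H](CC=C(C)C)OCc1ccc(OC)cc1
A4 | alternative 2 | cyclohexane cis-2,3-diol | C=C([C@H]1[C@H](O)[C@H](O)[C@@](C)(O)[C@@H](O[Si](CC)(CC)CC)[C@@H]1OCc1ccc(OC)cc1)[C@H](CC=C(C)C)OCc1ccc(OC)cc1
A5 | alternative 3 | open-chain C2 aldehyde with C1=C7 alkene (alkene geometry left open) | O=C[C@H](OCc1ccc(OC)cc1)[C@@]1(C)OC(C)(C)O[C@H]1[C@H](O[Si](C)(C)C(C)(C)C)C=C(C)[C@H](CC=C(C)C)O[Si](C)(C)C(C)(C)C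
A6 | alternative 3 | cyclohexanol with free C2 hydroxyl and C7=C14 methylene | C=C([C@H]1[C@H](O)[C@H](OCc2ccc(OC)cc2)[C@@]2(C)OC(C)(C)O[C@H]2[C@@H]1O[Si](C)(C)C(C)(C)C)[C@H](CC=C(C)C)O[Si](C)(C)C(C)(C)C
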